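Late in the midnight and summer runs the readings stood flat: from 12.0 min the starting material read zero within the scatter, and at 40.0 min the product read 14.6% and 39.9% of the charge, more in the summer run.

| flask | starting material | protic impurity | free catalyst | remark | time |
|---|---|---|---|---|---|
| midnight | 0.67 M | 1 M | 0.36 mol% (in portions, 4) | run made earlier; portions every 4.0 s |  |
| summer | 1.5 M | 1 M | 0.36 mol% (in portions, 4) | run made earlier; portions every 4.0 s |  |
| flask | 1.0 M | 1.00 M | 0.36 mol% (in portions, 4) | the portions of free catalyst follow each other after 4.0 s, the first at the start | 40 min |

| run | time / min | starting material / % | product / % |
|---|---|---|---|
| midnight | 3.00 | 1.0 | 14.6 |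
| midnight | 6.00 | 0.7 | 14.2 |
| midnight | 12.0 | 0 | 14.4 |
| midnight | 20.0 | 0 | 14.3 |
| midnight | 40.0 | 0 | 14.6 |
| summer | 3.00 | 0.4 | 40.0 |
| summer | 6.00 | 0.9 | 41.0 |
| summer | 12.0 | 0 | 38.8 |
| summer | 20.0 | 0.5 | 40.1 |
| summer | 40.0 | 0 | 39.9 |

(scatter of a reading: 0.5 percentage points)

- a reading or a percentage of product counts all its forms, free or not
- the reaction counts as stopped when no species that holds the starting material changes by six tenths of a point or more over the second half of the time
- a reading of starting material is of its free form alone

1. at 40 min, what has stopped the reaction, if anything has (all of the starting material has reacted / no working catalyst is left / it is still moving)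
2. part of the starting material gone at 40 min
3. the product standing at 40 min, as a percentage of the starting material charged

In concentrations the product was 0.0978 M at midnight and 0.599 M in summer. The missing 0.572 M and 0.901 M stayed below the charge of protic impurity, so I took them as lost to it one to one, which left 0.428 M and 0.0985 M of protic impurity.

I treated the two routes as parallel drains on the starting material, each first order in it. I froze the catalyst at its full charge, which made the route into product pseudo-first-order, but I let the protic impurity fall in the loss route, since it is not in excess. The starting material then cancels, and [product] = W[catalyst] ln([impurity charged]/[impurity left]). The midnight run gave 47.8 and the summer run 47.8, so I kept W = 47.8, the split factor: a selectivity factor, the rate into product over the rate of loss when catalyst and protic impurity stand equal, read for this portion schedule.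

The flask resembles the midnight run, with the same protic impurity and loading, but holds more catalyst, 3.60 mM. Its starting material equals its protic impurity, so the product fraction equals the fraction of protic impurity left. Solving that balance with 0.172 for W times the loading, I reckoned 24.3% of product, above the midnight reading, with starting material reading zero by 40 min.

The forecast said all of the starting material has reacted, with 100% conversion and 24% product, the loss running “in competition with catalysis”.

The flask gave all of the starting material has reacted, 100% conversion and 24.7% product.

    starting material + free catalyst → catalyst intermediate (k = 37.0 M⁻¹ s⁻¹)
    catalyst intermediate → free catalyst + product (k = 48.0 s⁻¹)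
    starting material + product ⇌ idle adduct, settled at all times (K = 12.0 M⁻¹)
    starting material + protic impurity → quenched substrate (k = 0.300 M⁻¹ s⁻¹)

From the 25% of protic impurity left in this flask, W gives 24.0% product. The product in this flask stood below the charge due to the loss to quenched substrate: the same flask run without that step gave 100% instead of 24.7%. In the neighbour charged with 0.25 M of starting material, W gives 0.0430 M for W[catalyst], and so 4.67% product. That neighbour gave 4.37%.

The runs come from a simulation for substances that don't exist.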